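The leftover was what I looked at first in the spring run: the target still to come after the last reading, because south repeats that charge and is read 2.00 h later.

| flask | substrate | coupling partner | capture agent | remark | time |
|---|---|---|---|---|---|
| spring | 0.20 M | 1 equiv | 0.010 M | run made earlier |  |
| summer | 0.20 M | 1.4 equiv | 0.010 M | run made earlier |  |
| noon | 0.20 M | 2.2 equiv | 0.010 M | run made earlier |  |
| south | 0.20 M | 1.00 equiv | 0.0100 M | everything together in a closed stirred flask, run for 6.0 h | 6.0 h |
| south-west | 0.20 M (fed, over 6.00 h) | 1.00 equiv | 0.0100 M | a stirred flask in which substrate is dosed at a steady rate over 6.00 h without added volume, worked up at 6.0 h | 6.0 h |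
| north | 0.20 M | 1.00 equiv | 0.0100 M | one stirred flow tank at steady state, fed with the mixture as stated, mean residence time 6.0 h |  |
| north-west | 0.20 M | 1.00 equiv (fed, over 6.00 h) | 0.0100 M | all but coupling partner at the start; coupling partner goes in evenly over 6.00 h, the run ends at 6.0 h | 6.0 h |

| spring: time / h | spring: target / % | summer: time / h | summer: target / % | noon: time / h | noon: target / % |
|---|---|---|---|---|---|
| 0.250 | 4.7 | 0.250 | 3.4 | 0.250 | 5.7 |
| 0.500 | 8.1 | 0.500 | 10.3 | 0.667 | 15.6 |
| 0.833 | 12.5 | 0.833 | 13.3 | 1.33 | 26.7 |
| 1.33 | 17.2 | 1.33 | 21.0 | 2.00 | 30.7 |
| 2.00 | 22.0 | 2.00 | 25.6 | 3.00 | 39.9 |
| 4.00 | 29.5 | 4.00 | 36.2 | 4.00 | 42.1 |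

(readings scatter by 1 percentage point)

- the stated concentrations are those of everything mixed, before any reaction; amounts are the same in each set-up
- the earlier runs were read with a standard deviation of 1 percentage point
- the feed brings no volume worth counting
- the earlier runs were made in a closed, stirred flask

- the set-up with the highest amount of target at the outlet or at the end, in percent of the substrate put in ("none" if the first two lie within 2 percentage points) (south / south-west / north / north-west / none)
- amount of target at the outlet or at the end, in percent of the substrate put in, south
- amount of target at the outlet or at the end, in percent of the substrate put in, south-west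
- amount of target at the outlet or at the end, in percent of the substrate put in, north
- amount of target at the outlet or at the end, in percent of the substrate put in, north-west

The spring run gained 22.0% in its first 2.00 h and 7.5 percentage points in the next stretch of equal length, which is less, so I read each stretch as keeping a fraction 0.341 of the gain before it. From below, south should hold at least the 29.5% read at 4.00 h, and from above, holding the last gain unshrunk through one more stretch gave 37.0%. I tightened both by hand. Summing all the shrinking gains put my ceiling, an estimate carrying the scatter of those readings, at 33.4%, and applying the fraction twice to the third gain lifted my floor to 30.4%, while applying it once gave my own figure, 32.1%.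

The same fraction means the leftover falls by a factor e every 1.86 h, and this leftover time, the relaxation time as read from the spring run, is what I carried to the other set-ups. I treated each fed slice as a small south with that ceiling. Averaging over the time each slice had left gave 23.4% for both dosed flasks, and averaging over the residence times of the tank gave 25.5% for north, so south came out ahead.

The forecast, reasoning “If activity dies with the clock, early reactant availability matters”, chose south with 34%, just above my ceiling, and gave 13% for south-west, 22% for north and 15% for north-west, all three below my figures.

The flasks gave 32.0% in south, under my ceiling, 24.6% in south-west, 25.1% in north and 24.6% in north-west, so south led, and the forecast stood 12 points and 9.6 points low on the two dosed flasks.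

    substrate + coupling partner ⇌ adduct (K = 8.08 M⁻¹, k = 1.28 M⁻¹ min⁻¹)
    adduct ⇌ target (K = 1.40, k = 0.00640 min⁻¹)
    capture agent + adduct → trapped intermediate (k = 0.0730 M⁻¹ min⁻¹)
    2 substrate → self-condensation product (k = 5.01 × 10⁻⁵ M⁻¹ min⁻¹)

In south, half of the turnover up to the asked time of substrate + coupling partner into adduct was done by 2.10 min, and half of that of adduct into target by 1.27 h, much later. Ceiling and leftover time give 24.7% for south at 2.5 h, and south read then holds 24.3%.

(Readings and results are calculated with made-up constants; noise was put on by code.)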